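**Plan**
- Labels used: lactone ring O1–C2(=O)–C3=C4(Br)–C5, exocyclic C6 (=CBr2) on C5, carbinol carbon C1' on C3.
- Retrosynthetic cuts, in order: the O–Si bond; C5=C6 (HBr added back to give C5H–C6Br3); the ring bond C4–C5, with one Br returned from C6 to C4; the ester link O1–C2 (acid chloride plus bromal); C3=C4 (dibromoolefination of a 2-oxo ester); C3=O (ozonolysis of a methylidene group); C3–C1' (Morita–Baylis–Hillman).
- Enabling feature: C4 and C6 flank C5 and together carry three Br. Opening C4–C5 with a Br shift turns the butenolide ring into an isomeric open ester of two gem-dibromoalkenes. One is an electron-poor C3=C4Br2 donor and the other a C5H=C6Br2 acceptor, held 1,5 by the planar chain C4–C3–C2–O1–C5.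
- One 5-exo bromine-atom-transfer cycloisomerisation therefore makes the only ring, the C4 vinyl bromide and the full bromine count at C6.
- Forward order: C1'–C3 chain, then C4, then the ester carrying C5–C6, then the ring, then the diene and the free OH.
- Stereochemistry: C1' (R) is set in step 1 by the β-isocupreidine-catalysed Morita–Baylis–Hillman reaction and is not touched again. The CHCl and C5 centres are transient.

Key step: step 8

Remark: β-isocupreidine, the hexafluoroisopropyl acrylate 2 and bromal 8 are taken as commercial.

Step 1
Reactants: 1 butanal; 2 1,1,1,3,3,3-hexafluoropropan-2-yl acrylate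
Product: 3 1,1,1,3,3,3-hexafluoropropan-2-yl (R)-3-hydroxy-2-methylidenehexanoate
Conditions: β-isocupreidine (10 mol %), DMF, −55 °C
Reagents that add atoms: none
Why: Asymmetric Morita–Baylis–Hillman reaction, in which the quinidine-derived amine adds to the activated acrylate and its phenolic OH organises the aldol and proton-transfer steps by hydrogen bonding, a combination known to give the (R)-carbinol with aliphatic aldehydes and so to set C1'.

Step 2
Reactants: 3 1,1,1,3,3,3-hexafluoropropan-2-yl (R)-3-hydroxy-2-methylidenehexanoate
Product: 4 1,1,1,3,3,3-hexafluoropropan-2-yl (R)-3-[(tert-butyldimethylsilyl)oxy]-2-methylidenehexanoate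
Conditions: TBSOTf, 2,6-lutidine, CH2Cl2, −78 to 0 °C
Reagents that add atoms: tert-butyldimethylsilyl triflate, CC(C)(C)[Si](C)(C)OS(=O)(=O)C(F)(F)F
Why: O-silylation with a non-nucleophilic base spares the activated ester and masks the alcohol against the phosphine/CBr4 and acid chloride steps, and C1' is not involved.

Step 3
Reactants: 4 1,1,1,3,3,3-hexafluoropropan-2-yl (R)-3-[(tert-butyldimethylsilyl)oxy]-2-methylidenehexanoate
Product: 5 1,1,1,3,3,3-hexafluoropropan-2-yl (R)-3-[(tert-butyldimethylsilyl)oxy]-2-oxohexanoate
Conditions: O3, CH2Cl2, −78 °C; then Me2S, −78 °C to rt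
Reagents that add atoms: ozone, [O-][O+]=O
Why: Criegee ozonolysis of the only C=C bond with neutral reductive work-up gives the 2-oxo ester without enolising the C1'–H next to the new ketone.

Step 4
Reactants: 5 1,1,1,3,3,3-hexafluoropropan-2-yl (R)-3-[(tert-butyldimethylsilyl)oxy]-2-oxohexanoate
Product: 6 1,1,1,3,3,3-hexafluoropropan-2-yl (R)-3-[(tert-butyldimethylsilyl)oxy]-2-(dibromomethylidene)hexanoate
Conditions: CBr4, PPh3, CH2Cl2, 0 °C to rt
Reagents that add atoms: carbon tetrabromide, BrC(Br)(Br)Br
Why: Ramirez dibromoolefination (first stage of the Corey–Fuchs sequence) works on ester-activated ketones, and its non-basic medium should leave the enolisable C1' centre intact.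

Step 5
Reactants: 6 1,1,1,3,3,3-hexafluoropropan-2-yl (R)-3-[(tert-butyldimethylsilyl)oxy]-2-(dibromomethylidene)hexanoate
Product: 7 (R)-3-[(tert-butyldimethylsilyl)oxy]-2-(dibromomethylidene)hexanoic acid
Conditions: LiOH, THF/H2O, 0 °C; then 1 M HCl to pH 3
Reagents that add atoms: lithium hydroxide, [Li+].[OH-]
Why: BAc2 saponification of the activated fluoroalkyl ester should be fast at 0 °C and outrun attack of hydroxide at the hindered C4, and the carboxylate formed switches off the acceptor.

Step 6
Reactants: 7 (R)-3-[(tert-butyldimethylsilyl)oxy]-2-(dibromomethylidene)hexanoic acid; 8 tribromoacetaldehyde (bromal)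
Product: 10 2,2,2-tribromo-1-chloroethyl (3R)-3-[(tert-butyldimethylsilyl)oxy]-2-(dibromomethylidene)hexanoate (both epimers at the CHCl carbon), via acid chloride 9 (not isolated)
Conditions: 1-chloro-N,N,2-trimethylprop-1-en-1-amine, CH2Cl2, 0 °C; then 8, Bu4NCl (5 mol %), rt
Reagents that add atoms: 1-chloro-N,N,2-trimethylprop-1-en-1-amine, CC(C)=C(Cl)N(C)C
Why: Neutral acid chloride formation is followed by the chloride-catalysed addition of an acyl chloride across the C=O of a trihaloacetaldehyde (α-chloroalkyl ester synthesis), which forms O1–C2 and brings in C5–C6, and the new CHCl centre is uncontrolled and vanishes in step 7.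

Step 7
Reactants: 10 2,2,2-tribromo-1-chloroethyl (3R)-3-[(tert-butyldimethylsilyl)oxy]-2-(dibromomethylidene)hexanoate
Product: 11 2,2-dibromoethenyl (R)-3-[(tert-butyldimethylsilyl)oxy]-2-(dibromomethylidene)hexanoate
Conditions: Zn dust (1.1 equiv), THF, 0 °C
Reagents that add atoms: none
Why: Boord-type reductive 1,2-elimination, in which zinc inserts into a weak C–Br bond of the CBr3 group much faster than into the vinylic C–Br bonds and the neighbouring chloride leaves, as in the known route from 1,2,2,2-tetrahaloethyl esters to 2,2-dihalovinyl esters.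

Step 8
Reactants: 11 2,2-dibromoethenyl (R)-3-[(tert-butyldimethylsilyl)oxy]-2-(dibromomethylidene)hexanoate
Product: 12 4-bromo-3-{(R)-1-[(tert-butyldimethylsilyl)oxy]butyl}-5-(tribromomethyl)furan-2(5H)-one (both epimers at C5)
Conditions: [Cu(dap)2]Cl (2 mol %; dap = 2,9-bis(4-methoxyphenyl)-1,10-phenanthroline), degassed MeCN (5 mM), green LED (530 nm), rt
Reagents that add atoms: none
Why: Proposed new method: the photoexcited monovalent copper complex should pass one electron to the conjugated C3=C4Br2 acrylate, the only easily reduced pi system of 11, so that bromide goes to copper and a sigma alpha-bromovinyl radical arises at C4; the invertomer whose orbital points to the C2 side adds to C5, and the C6 dibromoalkyl radical so formed takes bromine back from the divalent copper bromide, which makes the step a catalytic isomerisation that moves one bromine from C4 to C6. The closest known reaction types are the copper-photocatalysed Kharasch atom-transfer addition and cyclisation of polyhaloalkanes and the 5-exo cyclisation of vinyl radicals released from activated vinyl bromides by photoredox catalysis; what has not been shown is an sp2 C–Br donor with halogen rebound onto an enol-ester acceptor. The lactone ring closes 5-exo-trig: C4, C3, C2 and O1 lie in one plane, the radical orbital lies in that plane, and the C5=C6 pi bond can turn perpendicular to it by rotation about O1–C5. Regioselectivity (C5, not C6) follows from attack at the CH end of a vinylidene-dibromide-type alkene, which is the less hindered end and leaves the bromine-stabilised radical, and a beta-acyloxy radical does not fragment, unlike the corresponding carbanion or alkylpalladium species, which would expel the carboxylate O1. Chemoselectivity among the four C–Br bonds rests on the lower-lying acceptor orbital of the acrylate half, and re-activation of the CBr3 group of 12 is degenerate because that radical can only take bromine back. The new stereocentre C5 is not controlled by the remote C1' centre, both epimers are carried on, and C5 becomes trigonal in step 9.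

Step 9
Reactants: 12 4-bromo-3-{(R)-1-[(tert-butyldimethylsilyl)oxy]butyl}-5-(tribromomethyl)furan-2(5H)-one
Product: 14 4-bromo-5-(dibromomethylidene)-3-[(R)-1-hydroxybutyl]furan-2(5H)-one (target), via silyl ether 13 (not isolated)
Conditions: iPr2NEt (1.1 equiv), CH2Cl2, −20 to 0 °C; then HF·pyridine, 0 °C to rt
Reagents that add atoms: none
Why: E1cB dehydrobromination (the hindered amine removes the acidic gamma proton at C5 and bromide leaves from C6) gives the cross-conjugated dienyl lactone, and acidic fluoride desilylation then frees the C1' alcohol under conditions that this acid-stable, base-sensitive lactone should tolerate, with C1' untouched.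

**Compound list**
1 | butanal | CCCC=O | starting material
2 | 1,1,1,3,3,3-hexafluoropropan-2-yl acrylate | C=CC(=O)OC(C(F)(F)F)C(F)(F)F | starting material
3 | 1,1,1,3,3,3-hexafluoropropan-2-yl (R)-3-hydroxy-2-methylidenehexanoate | CCC[C@@H](O)C(=C)C(=O)OC(C(F)(F)F)C(F)(F)F | intermediate
4 | 1,1,1,3,3,3-hexafluoropropan-2-yl (R)-3-[(tert-butyldimethylsilyl)oxy]-2-methylidenehexanoate | CCC[C@@H](O[Si](C)(C)C(C)(C)C)C(=C)C(=O)OC(C(F)(F)F)C(F)(F)F | intermediate
5 | 1,1,1,3,3,3-hexafluoropropan-2-yl (R)-3-[(tert-butyldimethylsilyl)oxy]-2-oxohexanoate | CCC[C@@H](O[Si](C)(C)C(C)(C)C)C(=O)C(=O)OC(C(F)(F)F)C(F)(F)F | intermediate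
6 | 1,1,1,3,3,3-hexafluoropropan-2-yl (R)-3-[(tert-butyldimethylsilyl)oxy]-2-(dibromomethylidene)hexanoate | CCC[C@@H](O[Si](C)(C)C(C)(C)C)C(=C(Br)Br)C(=O)OC(C(F)(F)F)C(F)(F)F | intermediate
7 | (R)-3-[(tert-butyldimethylsilyl)oxy]-2-(dibromomethylidene)hexanoic acid | CCC[C@@H](O[Si](C)(C)C(C)(C)C)C(=C(Br)Br)C(=O)O | intermediate
8 | tribromoacetaldehyde (bromal) | O=CC(Br)(Br)Br | starting material
9 | (R)-3-[(tert-butyldimethylsilyl)oxy]-2-(dibromomethylidene)hexanoyl chloride | CCC[C@@H](O[Si](C)(C)C(C)(C)C)C(=C(Br)Br)C(=O)Cl | intermediate
10 | 2,2,2-tribromo-1-chloroethyl (3R)-3-[(tert-butyldimethylsilyl)oxy]-2-(dibromomethylidene)hexanoate, both CHCl epimers | CCC[C@@H](O[Si](C)(C)C(C)(C)C)C(=C(Br)Br)C(=O)OC(Cl)C(Br)(Br)Br | intermediate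
11 | 2,2-dibromoethenyl (R)-3-[(tert-butyldimethylsilyl)oxy]-2-(dibromomethylidene)hexanoate | CCC[C@@H](O[Si](C)(C)C(C)(C)C)C(=C(Br)Br)C(=O)OC=C(Br)Br | intermediate
12 | 4-bromo-3-{(R)-1-[(tert-butyldimethylsilyl)oxy]butyl}-5-(tribromomethyl)furan-2(5H)-one, both C5 epimers | CCC[C@@H](O[Si](C)(C)C(C)(C)C)C1=C(Br)C(C(Br)(Br)Br)OC1=O | intermediate
13 | 4-bromo-5-(dibromomethylidene)-3-{(R)-1-[(tert-butyldimethylsilyl)oxy]butyl}furan-2(5H)-one | CCC[C@@H](O[Si](C)(C)C(C)(C)C)C1=C(Br)C(=C(Br)Br)OC1=O | intermediate
14 | 4-bromo-5-(dibromomethylidene)-3-[(R)-1-hydroxybutyl]furan-2(5H)-one | CCC[C@@H](O)C1=C(Br)C(=C(Br)Br)OC1=O | target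

Total step count: 9. Longest linear sequence: 9 steps (from butanal 1).

**Steps most likely to fail**

Step 8.
- What may go wrong: electron transfer from the excited copper complex to 11 may be too slow. The vinyl radical invertomer that points to the side chain may take a hydrogen from the propyl chain by 1,5-transfer, or from the solvent. Either could happen before the ester has rotated into the s-cis form that the closure needs.
- Fallback (known chemistry): C4–C5 is made between two components and the ring is then closed at O1–C2. It sets out from 6.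
- Bromine–magnesium exchange with iPrMgCl in THF at −78 °C is directed by the ester carbonyl to the bromine cis to it. It gives 1,1,1,3,3,3-hexafluoropropan-2-yl (R,E)-3-bromo-3-(chloromagnesio)-2-{1-[(tert-butyldimethylsilyl)oxy]butyl}prop-2-enoate F1.
- This is added to excess bromal 8 at −78 °C. On warming, the magnesium alkoxide closes onto the activated ester in the same operation. The route is rejoined at 12.

Step 6.
- What may go wrong: addition of the hindered acyl chloride across the carbonyl group of bromal is reversible and may stall, and halide exchange at the trihalomethyl group may set in.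
- Fallback (enolate O-acylation in place of addition and reductive elimination): it sets out from 7, which is converted into 9 as before.
- Acid chloride 9 is added to commercial dibromoacetaldehyde and iPr2NEt in CH2Cl2 at −78 to 0 °C. The readily formed enolate is acylated on oxygen. The route is rejoined at 11, bypassing 10 and step 7.

Step 1.
- What may go wrong: slow conversion of the enolisable linear aldehyde, capture of the adduct by a second aldehyde molecule, self-aldol reaction, and erosion of enantiopurity.
- Fallback (resolution in place of asymmetric catalysis): it sets out from 1 and 2.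
- The DABCO-catalysed reaction at rt gives racemic 1,1,1,3,3,3-hexafluoropropan-2-yl 3-hydroxy-2-methylidenehexanoate F2.
- Acylative kinetic resolution follows, using isobutyric anhydride (0.6 equiv), iPr2NEt and the enantiomer of benzotetramisole that acylates the (S)-alcohol faster.
- This converts the unwanted enantiomer into 1,1,1,3,3,3-hexafluoropropan-2-yl (S)-3-(isobutyryloxy)-2-methylidenehexanoate F3, which is removed by chromatography. The unreacted (R)-alcohol is 3, where the route is rejoined.

**Further compounds**
F1 | step 8 | 1,1,1,3,3,3-hexafluoropropan-2-yl (R,E)-3-bromo-3-(chloromagnesio)-2-{1-[(tert-butyldimethylsilyl)oxy]butyl}prop-2-enoate | CCC[C@@H](O[Si](C)(C)C(C)(C)C)/C(=C(\Br)[Mg]Cl)C(=O)OC(C(F)(F)F)C(F)(F)F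
F0 | step 6 | none | none
F2 | step 1 | racemic 1,1,1,3,3,3-hexafluoropropan-2-yl 3-hydroxy-2-methylidenehexanoate | CCCC(O)C(=C)C(=O)OC(C(F)(F)F)C(F)(F)F
F3 | step 1 | 1,1,1,3,3,3-hexafluoropropan-2-yl (S)-3-(isobutyryloxy)-2-methylidenehexanoate | CCC[C@H](OC(=O)C(C)C)C(=C)C(=O)OC(C(F)(F)F)C(F)(F)F
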